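How slowly the gas gets in, held against how fast the starting material takes it up, is the question of this flask.

    gas phase ⇌ dissolved gas, rate k1*(csat - [dissolved gas]) (k1 = 0.027 s⁻¹, csat = 150 mM)
    starting material + dissolved gas ⇌ target (K2 = 9.8 M⁻¹, k2 = 0.016 M⁻¹ s⁻¹)
    2 dissolved gas → homo dimer (k3 = 0.010 M⁻¹ s⁻¹)
    starting material + target → side product (k4 = 0.0032 M⁻¹ s⁻¹)

starting material 0.80 M; gas phase 150 mM (held); time 6.0 min

- alder: doubling the transfer coefficient of step 1, all else as stated
- maple: doubling the saturation concentration of gas phase, all else as stated

- in percentages every species weighs as the starting material in it: one side product counts as two
- two of one species on the left: rate k times its square, two consumed each time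
- at the start none of the gas is dissolved
- run time (flask): 6.0 min

1. amount of target at 6.0 min, in percent of the starting material charged
2. concentration of dissolved gas in solution at 1.5 min, in percent of saturation
3. the change that raises the amount of target at 6.0 min, in percent of the starting material charged most ("none" if none brings more than 2 percentage points) (alder / maple / none)
4. amount of target at 6.0 min, in percent of the starting material charged, after maple

How soon does c(dissolved gas) close in on its balance? Early on it relaxes under two first-order rates that add: the transfer coefficient, and the forward constant of target formation times c(starting material), a pseudo-first-order uptake. Their sum gives a relaxation time of 25.1 s, shorter than 1.5 min, so the gap has shrunk to 2.78% of itself by then.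

What level does it approach? The balance fraction at the charge, 67.8% of saturation: the transfer coefficient divided by that same sum. Homo dimer formation adds a loss rate of 0.00204 s⁻¹, less than the 0.0128 s⁻¹ of uptake, so it is dropped here. My reckoning for sat is therefore 65.9%.

Which change helps more? The forward rate of target formation is proportional to c(dissolved gas). Alder lifts the balance fraction by a factor of 1.19, while maple leaves the fraction alone and doubles saturation, a larger lift, so I choose maple. For y the hand stops: target's half-life by over-reaction alone, the other concentrations as charged, is 4.5 min, shorter than 6.0 min.

The forecast gives y 25% (22% to 28%), sat 65% (61% to 70%), maple as best, and yb 41% (36% to 46%), on these grounds: “Doubling saturation nearly doubles the dissolved gas”.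

The simulation gives y 25.2%, sat 65.9%, maple as best and yb 40.8%. Maple gains 16 percentage points, alder 3.2 points. The balance fraction, taken with the 76.7% of starting material left at 3.00 min, gives 73.3%, and the flask then reads 71.8%.

In the neighbour charged with 0.20 M of starting material, the fraction gives 89.4% at the charge and 93.6% with the 57.6% left at 6.0 min. That neighbour reads 87.9% of saturation at 6.00 min, with y at 35.9%.

Its constants are assumed; the flask was simulated.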